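The beta run, at 31 °C against 25 °C and richer in J, fell from 31.2% of G to 19.7% within 10.0 min. The epsilon flask falls as well, from 49.4% to 31.2% within 20.0 min. That beta comparison is not clean, but it gives me no ground to heat the next run. I keep the epsilon charge and temperature and have to decide what to do at 20 min.

| setting | epsilon | beta | flask |
|---|---|---|---|
| J | 0.20 M | 0.40 M | 0.20 M |
| Q | 0.18 M | 0.18 M | 0.180 M |
| X | 0.040 M | 0.040 M | 0.0400 M |
| temperature | 25 °C | 31 °C | 25 °C |
| remark | the very flask that is asked about, followed so far | run made earlier |  |
| time |  |  | 20 min |

- epsilon (time / min: G / %): 1.50: 49.4; 2.50: 47.5; 4.00: 44.4; 8.00: 40.5; 12.0: 37.4; 20.0: 31.2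
- beta (time / min: G / %): 0.833: 31.2; 1.33: 28.8; 2.00: 26.3; 4.00: 24.4; 6.00: 24.2; 10.0: 19.7

(readings scatter by 1 percentage point)

- north-east: at 20 min raise the temperature by 25 K, then wait 10 min
- west: at 20 min take out 90% of the E then present, then wait 10 min
- south: at 20 min add Q, 100% of the amount charged, then wait 10 min
- south-west: change nothing and wait 10 min more

- additions bring no volume worth counting
- the numbers in the tables scatter with a standard deviation of 1 percentage point
- steps that have been proposed: Q + X -> L; J + Q <-> G + E; Q -> Z

- G, in percent of the J first charged, at 20 min
- the remedy with the largest gain of G, or "none" below 2 percentage points (north-east / west / south / south-west / none)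
- G present, in percent of the J first charged, after south
- G present, in percent of the J first charged, after south-west

I reckon with one number, the balance quotient: G times E over J times free Q, with E counted equal to G, one E forming with each G. This is the equilibrium constant of J + Q ⇌ G + E. Free Q is the unknown. At the first reading, 1.50 min, I guess the Q lost by ways other than into G lies between nothing and the charge of X, and I replace that range by its mean. This gives 1.58, and the two ends give 1.19 and 2.34.

The last reading then implies 0.0180 M of free Q. Adding Q raises that to 0.198 M, and the balance then reaches 62.8% of G before further drain, a jump of 32 percentage points.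

Now I check the error of the mean. Taking out E turns free Q into G, and even at the low end of the constant that free Q is 0.0238 M, or 11.9% of the J charged, which is less than the 28 points that adding Q gives at that same end. My decision is to add Q at 20 min.

The forecast agrees on the choice: south. It gives 31.5% (30.3% to 32.7%) now, 51% (44% to 58%) after south and 26.3% (24% to 28.5%) after south-west. It says “Adding Q re-equilibrates G to about 68%, then drain lowers it to about 51%”. Its constant is 2.5 where mine is 1.58, and my jump stops at 62.8%, not its 68%.

    Q + X → L (k = 2.53 M⁻¹ min⁻¹, Ea = 52.0 kJ mol⁻¹)
    J + Q ⇌ G + E (K = 1.45, k = 11.1 M⁻¹ min⁻¹, Ea = 57.0 kJ mol⁻¹, ΔH = −27.0 kJ mol⁻¹)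
    Q → Z (k = 0.0785 min⁻¹, Ea = 95.0 kJ mol⁻¹)
    (constants at 25 °C)

The new flask gives 32.4% of G, then 51.8% after south, with a gain of 19 points, and 27.8% after south-west, each within the forecast's range. At 20.0 min in this flask, J + Q and G + E relax by that step alone, both ways together, with a half-life of 0.255 min, far shorter than the 25.1 min of the whole flask's slowest mode, and my constant turns 32.4% of G into 10.9% of the Q charged, against 11.5% present. Left to 200 min, this flask holds 8.13% of G, which the constant turns into 0.508% of the Q charged, against 0.533% present.

(The runs are calculated for an exercise; the scatter is artificial.)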